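The earlier runs and the new flask stem from a simulated flask for an exercise; scatter was added.

The 4 questions on this flask, 0.30 M of E with 0.20 mM of J for 30 min, come down to one. In the birch and elm runs E already reads 0.1% and 0.3% at the first readings, 2.50 min and 5.00 min, and X and Q then stay flat within the scatter, so what remains is how E divides between X and Q.

| setting | birch | elm | flask |
|---|---|---|---|
| E | 0.30 M | 0.30 M | 0.30 M |
| J | 0.13 mM | 0.30 mM | 0.20 mM |
| remark | run made earlier | run made earlier |  |
| time |  |  | 30 min |

- birch (time / min: E / %, X / %, Q / %): 2.50: 0.1, 84.9, 15.0; 6.00: 0.6, 85.0, 14.8; 12.0: 0.1, 85.3, 14.7; 20.0: 0, 85.0, 15.1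
- elm (time / min: E / %, X / %, Q / %): 5.00: 0.3, 92.3, 7.9; 10.0: 0, 92.0, 8.1; 15.0: 0, 91.6, 7.3; 20.0: 0, 92.4, 7.7

(readings scatter by 0.3 percentage points)

- percentages count the E that a species holds: one Q counts as two
- candidate steps: E + D -> Q; E -> D; J + D -> J + X
- the reaction counts as stopped when no species that holds the E changes by six tenths of a point or more over the second half of the time

- the state of affairs at 30 min: stopped, and by what, or still going (no working catalyst is left / all of E has reacted / it is still moving)
- conversion of E at 30 min
- amount of X at 30 min, in percent of the E charged
- amount of Q at 30 min, in percent of the E charged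

Two chemists dispute that division. The first holds that D is shared between J, which gives X, and E, which gives Q. The forecast is hers: all of E has reacted, 100% conversion, 89.2% of X and 10.8% of Q, on the ground that “Q is favoured while E is high and J is low”. The second keeps to the readings and draws a straight line in J, from 85.0% of X in birch to 92.1% in elm, which reads 87.9% at the J of this flask.

I side with the first, by a cheaper road than integrating. Multiply the mean Q/X of a run by the J charged: birch gives 0.0228 mM and elm 0.0253 mM, and their mean, 0.0240 mM, is the split charge s, a selectivity factor in the form of an amount of J, read at the E of these runs. The two readings differ by 10.3%, so s is a working figure rather than a constant. On her sharing, Q/X goes nearly as s/J and rises in step with E, so this flask should have Q/X of 0.120, which makes X 89.3% and Q 10.7%, my own figures, beside the forecast's.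

The flask gives 89.1% of X and 10.9% of Q at 100% conversion, the state being all of E has reacted, so the first chemist stands, while the line lies 1.2 percentage points low and keeps its ground at the J of birch and elm, through which it was drawn.

    E + D → Q (k = 0.210 L mol⁻¹ s⁻¹)
    E → D (k = 0.0610 s⁻¹)
    J + D → J + X (k = 2200 L mol⁻¹ s⁻¹)

In this flask E was down to 0.364% at 1.50 min, and s read from its Q/X comes to 0.0245 mM. Carried to a neighbour flask with 0.75 M of E, the split charge scaled with E gives Q/X of 0.300, so X of 76.9%, and that neighbour flask holds 77.3% of X and 22.7% of Q.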